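**Retrosynthetic overview**
1. Target 33 ⇒ late C8–O acylation (Yamaguchi) with TBS-protected 2-(hydroxymethyl)acrylic acid, after unveiling the α-methylene lactone from a masked C13–OPMB group on a ten-membered core that already carries C9–OAc.
2. Cyclodecene (ring B) ⇒ ring-closing metathesis forming C1=C10 between a terminal alkene and a Baylis–Hillman-type acrylate; C9–C10 from a C9 aldehyde and an α-aluminated acrylate (Felkin–Anh).
3. C8 ⇒ ketoreductase reduction of an α-hydroxy ketone; C7–C8 ⇒ anti-selective cuprate (acyl-anion equivalent) conjugate addition to a butenolide; C13 by enolate alkylation.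
4. γ-Lactone (ring A) ⇒ propiolate addition to an epoxy aldehyde, chelation-controlled ynone reduction (C6), semi-hydrogenation and lactonisation.
5. Oxirane (C4, C5) ⇒ Sharpless epoxidation of (Z)-3-methylhepta-2,6-dien-1-ol made from hex-1-en-5-yne; ring order: oxirane → γ-lactone → cyclodecene.

Convention: locants C1–C15 are the germacrane positions of the target (C12 lactone C=O, C13 exocyclic CH2, C14 ester carbon, C15 methyl); Ox = (2S,3R)-3-(but-3-en-1-yl)-3-methyloxiran-2-yl, PMB = 4-methoxybenzyl, TES = triethylsilyl, TBS = tert-butyldimethylsilyl.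

**Route**

Step 1
Reactants: 1 hex-1-en-5-yne
Product: 2 methyl hept-6-en-2-ynoate
Conditions: n-BuLi, THF, −78 °C; ClCO2Me, −78 → 0 °C
Reagents that add atoms: methyl chloroformate, COC(=O)Cl
Why: Acetylide C-acylation works because n-BuLi removes only the alkyne proton and the lithium acetylide is trapped by the chloroformate; no stereocentre is formed.

Step 2
Reactants: 2 methyl hept-6-en-2-ynoate
Product: 3 methyl (2Z)-3-methylhepta-2,6-dienoate
Conditions: Me2CuLi (from MeLi, CuI), THF, −78 °C; MeOH quench at −78 °C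
Reagents that add atoms: lithium dimethylcuprate, [Li+].C[Cu-]C
Why: syn-Carbocupration (conjugate addition) of the ynoate with cold protonation puts the new methyl cis to H, so the butenyl chain ends cis to the ester, which is the (Z)-alkene needed for the cis-epoxide.

Step 3
Reactants: 3 methyl (2Z)-3-methylhepta-2,6-dienoate
Product: 4 (2Z)-3-methylhepta-2,6-dien-1-ol
Conditions: iBu2AlH (2.2 equiv), CH2Cl2, −78 °C
Reagents that add atoms: none
Why: 1,2-Reduction of the enoate by the aluminium hydride gives the allylic alcohol without touching either alkene or the alkene geometry.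

Step 4
Reactants: 4 (2Z)-3-methylhepta-2,6-dien-1-ol
Product: 5 [(2S,3R)-3-(but-3-en-1-yl)-3-methyloxiran-2-yl]methanol
Conditions: Ti(OiPr)4 (10 mol %), L-(+)-diethyl tartrate (12 mol %), t-BuOOH, 4 Å MS, CH2Cl2, −20 °C
Reagents that add atoms: tert-butyl hydroperoxide, CC(C)(C)OO
Why: Sharpless asymmetric epoxidation delivers oxygen to one face of the allylic alcohol only (same sense as nerol → (2S,3R)-epoxynerol, about 90–94 % ee), setting C4 and C5 as the first stereocentres while the unactivated terminal alkene is inert.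

Step 5
Reactants: 5 [(2S,3R)-3-(but-3-en-1-yl)-3-methyloxiran-2-yl]methanol
Product: 6 (2R,3R)-3-(but-3-en-1-yl)-3-methyloxirane-2-carbaldehyde
Conditions: TEMPO (10 mol %), PhI(OAc)2, CH2Cl2, 0 °C → rt
Reagents that add atoms: none
Why: Oxoammonium (TEMPO) oxidation stops at the aldehyde under near-neutral conditions, so the acid-sensitive trisubstituted epoxide and the α-stereocentre survive.

Step 6
Reactants: 6 (2R,3R)-3-(but-3-en-1-yl)-3-methyloxirane-2-carbaldehyde; 7 methyl prop-2-ynoate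
Product: 8 methyl 4-hydroxy-4-Ox-but-2-ynoate (both C6 epimers)
Conditions: 7, LiN(SiMe3)2, THF, −78 °C; then 6, −78 °C
Reagents that add atoms: none
Why: 1,2-Addition of lithium methyl propiolate to the aldehyde is fast at −78 °C and the C6 epimer mixture does not matter because C6 is reset in steps 7 and 8.

Step 7
Reactants: 8 methyl 4-hydroxy-4-Ox-but-2-ynoate
Product: 9 methyl 4-[(2R,3R)-3-(but-3-en-1-yl)-3-methyloxiran-2-yl]-4-oxobut-2-ynoate
Conditions: Dess–Martin periodinane, NaHCO3, CH2Cl2, 0 °C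
Reagents that add atoms: none
Why: Buffered Dess–Martin oxidation converts the propargylic alcohol into the ynone without acid that would open the epoxide.

Step 8
Reactants: 9 methyl 4-[(2R,3R)-3-(but-3-en-1-yl)-3-methyloxiran-2-yl]-4-oxobut-2-ynoate
Product: 10 methyl (4S)-4-hydroxy-4-Ox-but-2-ynoate
Conditions: Zn(BH4)2, Et2O, −30 °C
Reagents that add atoms: none
Why: Chelation-controlled hydride reduction works because zinc bridges the ketone and epoxide oxygens and hydride enters from the face remote from C4, giving the anti (erythro) epoxy alcohol, which is C6 (S).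

Step 9
Reactants: 10 methyl (4S)-4-hydroxy-4-Ox-but-2-ynoate
Product: 12 (5S)-5-Ox-furan-2(5H)-one, via Z-hydroxy enoate 11 (not isolated)
Conditions: H2 (1 atm), Pd/CaCO3 poisoned with Pb(OAc)2, quinoline, EtOAc, rt; lactonises on concentration over SiO2
Reagents that add atoms: none
Why: Lindlar-type semi-hydrogenation gives the (Z)-enoate (the alkyne reacts much faster than the terminal alkene, so hydrogen uptake is stopped at one equivalent), and its γ-hydroxyl closes the butenolide by acyl substitution with C6 untouched.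

Step 10
Reactants: 12 (5S)-5-Ox-furan-2(5H)-one; 13 ethyl vinyl ether
Product: 14 (4S,5S)-4-(1-ethoxyethenyl)-5-Ox-oxolan-2-one
Conditions: 13, t-BuLi, THF, −78 → 0 °C; CuI (0.5 equiv), −78 °C; then 12, −78 °C
Reagents that add atoms: none
Why: Conjugate addition of the Gilman cuprate of 1-ethoxyvinyl (an acyl-anion equivalent) to the butenolide occurs anti to the C6 substituent, setting C7 with the 6,7-trans relationship of the target.

Step 11
Reactants: 14 (4S,5S)-4-(1-ethoxyethenyl)-5-Ox-oxolan-2-one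
Product: 15 (3R,4S,5S)-4-(1-ethoxyethenyl)-3-(PMB-oxymethyl)-5-Ox-oxolan-2-one
Conditions: LiN(SiMe3)2, THF, −78 °C; PMBOCH2Cl, −78 → −40 °C
Reagents that add atoms: 4-methoxybenzyl chloromethyl ether, COc1ccc(COCCl)cc1
Why: Lactone enolate alkylation with the reactive alkoxymethyl chloride occurs trans to the C7 substituent and installs C13 as a masked methylene (the C11 centre is temporary).

Step 12
Reactants: 15 (3R,4S,5S)-4-(1-ethoxyethenyl)-3-(PMB-oxymethyl)-5-Ox-oxolan-2-one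
Product: 17 (3R,4S,5S)-4-(hydroxyacetyl)-3-(PMB-oxymethyl)-5-Ox-oxolan-2-one, via epoxy ether 16 (not isolated)
Conditions: dimethyldioxirane (1.05 equiv, acetone), CH2Cl2, −78 → −40 °C; then pH 7 aqueous buffer
Reagents that add atoms: dimethyldioxirane, CC1(C)OO1; water, O
Why: Rubottom-type epoxidation is selective because the electron-rich enol ether reacts far faster than the terminal alkene, and hydrolysis of the epoxy ether gives the α-hydroxy ketone.

Step 13
Reactants: 17 (3R,4S,5S)-4-(hydroxyacetyl)-3-(PMB-oxymethyl)-5-Ox-oxolan-2-one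
Product: 18 (3R,4R,5S)-4-[(1S)-1,2-dihydroxyethyl]-3-(PMB-oxymethyl)-5-Ox-oxolan-2-one
Conditions: ketoreductase (KRED, NADPH-dependent, anti-Prelog type from a screening panel), NADP+ (cat.), i-PrOH (10 vol %), phosphate buffer pH 7.0, DMSO (5 vol %), 30 °C
Reagents that add atoms: none
Why: Enzymatic carbonyl reduction sets C8 (S) under catalyst control, because the ketoreductase distinguishes the small CH2OH side from the bulky lactone side of the ketone; the neutral buffer is tolerated by lactone and epoxide, and isopropanol recycles the cofactor.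

Step 14
Reactants: 18 (3R,4R,5S)-4-[(1S)-1,2-dihydroxyethyl]-3-(PMB-oxymethyl)-5-Ox-oxolan-2-one
Product: 19 (3R,4S,5S)-4-[(1S)-1,2-bis(TES-oxy)ethyl]-3-(PMB-oxymethyl)-5-Ox-oxolan-2-one
Conditions: TESCl (2.5 equiv), imidazole, DMF, 0 °C → rt
Reagents that add atoms: chlorotriethylsilane, CC[Si](Cl)(CC)CC
Why: Silylation with the chlorosilane and imidazole protects both hydroxyls without a Lewis acid that could open the epoxide.

Step 15
Reactants: 19 (3R,4S,5S)-4-[(1S)-1,2-bis(TES-oxy)ethyl]-3-(PMB-oxymethyl)-5-Ox-oxolan-2-one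
Product: 20 (3R,4S,5S)-4-[(1S)-2-oxo-1-(TES-oxy)ethyl]-3-(PMB-oxymethyl)-5-Ox-oxolan-2-one
Conditions: (COCl)2, DMSO, CH2Cl2, −78 → −40 °C; Et3N, −78 → 0 °C
Reagents that add atoms: none
Why: Swern oxidation attacks the unhindered primary TES ether directly (chlorosulfonium-induced desilylation, then oxidation) while the secondary TES ether at C8 is untouched, giving the α-silyloxy aldehyde in one operation.

Step 16
Reactants: 20 (3R,4S,5S)-4-[(1S)-2-oxo-1-(TES-oxy)ethyl]-3-(PMB-oxymethyl)-5-Ox-oxolan-2-one; 7 methyl prop-2-ynoate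
Product: 21 (3R,4S,5S)-4-[(1S,2R)-2-hydroxy-3-(methoxycarbonyl)-1-(TES-oxy)but-3-en-1-yl]-3-(PMB-oxymethyl)-5-Ox-oxolan-2-one
Conditions: 7, iBu2AlH, N-methylmorpholine N-oxide, THF, 0 °C; then 20, 0 °C → rt
Reagents that add atoms: none
Why: Vinylalumination gives the Baylis–Hillman-type adduct because the α-aluminated acrylate from hydroalumination of the propiolate adds to the aldehyde under Felkin–Anh control (C8–OTES anti to the nucleophile), setting C9 (R) as the 8,9-anti isomer.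

Step 17
Reactants: 21 (3R,4S,5S)-4-[(1S,2R)-2-hydroxy-3-(methoxycarbonyl)-1-(TES-oxy)but-3-en-1-yl]-3-(PMB-oxymethyl)-5-Ox-oxolan-2-one
Product: 22 (3R,4S,5S)-4-[(1S,2R)-2-acetoxy-3-(methoxycarbonyl)-1-(TES-oxy)but-3-en-1-yl]-3-(PMB-oxymethyl)-5-Ox-oxolan-2-one
Conditions: Ac2O, pyridine, DMAP (cat.), CH2Cl2, 0 °C
Reagents that add atoms: acetic anhydride, CC(=O)OC(C)=O
Why: Acetylation installs the C9 acetate of the target, which also protects the allylic alcohol during metathesis.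

Step 18
Reactants: 22 (3R,4S,5S)-4-[(1S,2R)-2-acetoxy-3-(methoxycarbonyl)-1-(TES-oxy)but-3-en-1-yl]-3-(PMB-oxymethyl)-5-Ox-oxolan-2-one
Product: 23 methyl 9-acetoxy-4,5-epoxy-13-(PMB-oxy)-8-(TES-oxy)-11,13-dihydrogermacr-1(10)-en-12,6-olid-14-oate (C4–C9 as in 33; C13 trans to C8)
Conditions: second-generation Hoveyda–Grubbs catalyst [RuCl2(H2IMes)(=CH-C6H4-2-OiPr)] (10 mol %), toluene (1 mM), 80 °C
Reagents that add atoms: none
Why: Ring-closing metathesis loads ruthenium on the monosubstituted C1 alkene and closes onto the only acrylate present (the lactone methylene is still masked); the ten-membered ring enforces the ring-cis C1=C10 geometry of the target and ethylene loss drives the reaction.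

Step 19
Reactants: 23 methyl 9-acetoxy-4,5-epoxy-13-(PMB-oxy)-8-(TES-oxy)-11,13-dihydrogermacr-1(10)-en-12,6-olid-14-oate
Product: 24 methyl 9-acetoxy-4,5-epoxy-13-hydroxy-8-(TES-oxy)-11,13-dihydrogermacr-1(10)-en-12,6-olid-14-oate
Conditions: DDQ, CH2Cl2/pH 7 buffer, 0 °C
Reagents that add atoms: none
Why: Oxidative PMB ether cleavage (benzylic hydride abstraction by DDQ) is neutral and leaves the silyl ether, acetate, epoxide and electron-poor alkene untouched.

Step 20
Reactants: 24 methyl 9-acetoxy-4,5-epoxy-13-hydroxy-8-(TES-oxy)-11,13-dihydrogermacr-1(10)-en-12,6-olid-14-oate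
Product: 26 methyl 9-acetoxy-4,5-epoxy-8-(TES-oxy)germacra-1(10),11(13)-dien-12,6-olid-14-oate (C4–C9 as in 33), via mesylate 25 (not isolated)
Conditions: MsCl, Et3N, CH2Cl2, 0 °C; then DBU (1.1 equiv), 0 °C
Reagents that add atoms: none
Why: Mesylation followed by E1cB elimination of the β-mesyloxy lactone can only give the exocyclic C11=C13 alkene and removes the temporary C11 stereocentre.

Step 21
Reactants: 26 methyl 9-acetoxy-4,5-epoxy-8-(TES-oxy)germacra-1(10),11(13)-dien-12,6-olid-14-oate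
Product: 27 methyl 9-acetoxy-4,5-epoxy-8-hydroxygermacra-1(10),11(13)-dien-12,6-olid-14-oate (C4–C9 as in 33)
Conditions: HF·pyridine, excess pyridine, THF, 0 °C
Reagents that add atoms: none
Why: Fluoride desilylation buffered with pyridine removes the secondary TES ether without opening the epoxide, and keeps the medium mild enough to hold back 9→8 acetyl migration.

Step 22
Reactants: 28 methyl 2-(hydroxymethyl)prop-2-enoate
Product: 29 methyl 2-[(TBS-oxy)methyl]prop-2-enoate
Conditions: TBSCl, imidazole, CH2Cl2, 0 °C → rt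
Reagents that add atoms: tert-butyldimethylsilyl chloride, CC(C)(C)[Si](C)(C)Cl
Why: Silylation of the primary allylic alcohol protects it so the acid can be activated later without self-acylation.

Step 23
Reactants: 29 methyl 2-[(TBS-oxy)methyl]prop-2-enoate
Product: 30 2-[(TBS-oxy)methyl]prop-2-enoic acid
Conditions: LiOH, THF/H2O, 0 °C; then 1 M HCl to pH 4
Reagents that add atoms: lithium hydroxide, [Li+].[OH-]
Why: Saponification of the unhindered methyl ester at 0 °C leaves the TBS ether in place.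

Step 24
Reactants: 27 methyl 9-acetoxy-4,5-epoxy-8-hydroxygermacra-1(10),11(13)-dien-12,6-olid-14-oate; 30 2-[(TBS-oxy)methyl]prop-2-enoic acid
Product: 32 methyl 9-acetoxy-4,5-epoxy-8-{2-[(TBS-oxy)methyl]prop-2-enoyloxy}germacra-1(10),11(13)-dien-12,6-olid-14-oate (C4–C9 as in 33), via mixed anhydride 31 (not isolated)
Conditions: 30, 2,4,6-trichlorobenzoyl chloride, Et3N, toluene, rt; then 27, DMAP, rt
Reagents that add atoms: none
Why: Yamaguchi esterification acylates the hindered secondary C8 hydroxyl through the mixed anhydride faster than the neighbouring acetate can migrate, with retention at C8.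

Step 25
Reactants: 32 methyl 9-acetoxy-4,5-epoxy-8-{2-[(TBS-oxy)methyl]prop-2-enoyloxy}germacra-1(10),11(13)-dien-12,6-olid-14-oate
Product: 33 CNP0147016.1, methyl 9-acetoxy-4,5-epoxy-8-[2-(hydroxymethyl)prop-2-enoyloxy]germacra-1(10),11(13)-dien-12,6-olid-14-oate
Conditions: HF·pyridine, excess pyridine, THF, 0 °C → rt
Reagents that add atoms: none
Why: Fluoride desilylation of the primary allylic TBS ether is fast under buffered conditions that leave the epoxide, both Michael acceptors and the three esters intact.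

**Compound list**
1 | hex-1-en-5-yne | C=CCCC#C | starting material
2 | methyl hept-6-en-2-ynoate | C=CCCC#CC(=O)OC | intermediate
3 | methyl (2Z)-3-methylhepta-2,6-dienoate | C=CCC/C(C)=C\C(=O)OC | intermediate
4 | (2Z)-3-methylhepta-2,6-dien-1-ol | C=CCC/C(C)=C\CO | intermediate
5 | [(2S,3R)-3-(but-3-en-1-yl)-3-methyloxiran-2-yl]methanol | OC[C@@H]1O[C@]1(C)CCC=C | intermediate
6 | (2R,3R)-3-(but-3-en-1-yl)-3-methyloxirane-2-carbaldehyde | O=C[C@@H]1O[C@]1(C)CCC=C | intermediate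
7 | methyl prop-2-ynoate (methyl propiolate) | C#CC(=O)OC | starting material
8 | methyl 4-hydroxy-4-Ox-but-2-ynoate, both C6 epimers | COC(=O)C#CC(O)[C@@H]1O[C@]1(C)CCC=C | intermediate
9 | methyl 4-[(2R,3R)-3-(but-3-en-1-yl)-3-methyloxiran-2-yl]-4-oxobut-2-ynoate | COC(=O)C#CC(=O)[C@@H]1O[C@]1(C)CCC=C | intermediate
10 | methyl (4S)-4-hydroxy-4-Ox-but-2-ynoate (anti epoxy alcohol) | COC(=O)C#C[C@H](O)[C@@H]1O[C@]1(C)CCC=C | intermediate
11 | methyl (2Z,4S)-4-hydroxy-4-Ox-but-2-enoate | COC(=O)/C=C\[C@H](O)[C@@H]1O[C@]1(C)CCC=C | intermediate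
12 | (5S)-5-Ox-furan-2(5H)-one | O=C1O[C@H]([C@@H]2O[C@]2(C)CCC=C)C=C1 | intermediate
13 | ethyl vinyl ether (ethoxyethene) | C=COCC | starting material
14 | (4S,5S)-4-(1-ethoxyethenyl)-5-Ox-oxolan-2-one (C7 substituent trans to C5) | O=C1O[C@H]([C@@H]2O[C@]2(C)CCC=C)[C@@H](C(=C)OCC)C1 | intermediate
15 | (3R,4S,5S)-4-(1-ethoxyethenyl)-3-(PMB-oxymethyl)-5-Ox-oxolan-2-one (all-trans) | O=C1O[C@H]([C@@H]2O[C@]2(C)CCC=C)[C@@H](C(=C)OCC)[C@@H]1COCc3ccc(OC)cc3 | intermediate
16 | (3R,4S,5S)-4-(2-ethoxyoxiran-2-yl)-3-(PMB-oxymethyl)-5-Ox-oxolan-2-one, both epimers at the new oxirane carbon | O=C1O[C@H]([C@@H]2O[C@]2(C)CCC=C)[C@@H](C2(OCC)CO2)[C@@H]1COCc3ccc(OC)cc3 | intermediate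
17 | (3R,4S,5S)-4-(hydroxyacetyl)-3-(PMB-oxymethyl)-5-Ox-oxolan-2-one | O=C1O[C@H]([C@@H]2O[C@]2(C)CCC=C)[C@@H](C(=O)CO)[C@@H]1COCc3ccc(OC)cc3 | intermediate
18 | (3R,4R,5S)-4-[(1S)-1,2-dihydroxyethyl]-3-(PMB-oxymethyl)-5-Ox-oxolan-2-one | O=C1O[C@H]([C@@H]2O[C@]2(C)CCC=C)[C@@H]([C@H](O)CO)[C@@H]1COCc3ccc(OC)cc3 | intermediate
19 | (3R,4S,5S)-4-[(1S)-1,2-bis(TES-oxy)ethyl]-3-(PMB-oxymethyl)-5-Ox-oxolan-2-one | O=C1O[C@H]([C@@H]2O[C@]2(C)CCC=C)[C@@H]([C@H](O[Si](CC)(CC)CC)CO[Si](CC)(CC)CC)[C@@H]1COCc3ccc(OC)cc3 | intermediate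
20 | (3R,4S,5S)-4-[(1S)-2-oxo-1-(TES-oxy)ethyl]-3-(PMB-oxymethyl)-5-Ox-oxolan-2-one | O=C1O[C@H]([C@@H]2O[C@]2(C)CCC=C)[C@@H]([C@H](O[Si](CC)(CC)CC)C=O)[C@@H]1COCc3ccc(OC)cc3 | intermediate
21 | (3R,4S,5S)-4-[(1S,2R)-2-hydroxy-3-(methoxycarbonyl)-1-(TES-oxy)but-3-en-1-yl]-3-(PMB-oxymethyl)-5-Ox-oxolan-2-one | O=C1O[C@H]([C@@H]2O[C@]2(C)CCC=C)[C@@H]([C@H](O[Si](CC)(CC)CC)[C@H](O)C(=C)C(=O)OC)[C@@H]1COCc3ccc(OC)cc3 | intermediate
22 | (3R,4S,5S)-4-[(1S,2R)-2-acetoxy-3-(methoxycarbonyl)-1-(TES-oxy)but-3-en-1-yl]-3-(PMB-oxymethyl)-5-Ox-oxolan-2-one | O=C1O[C@H]([C@@H]2O[C@]2(C)CCC=C)[C@@H]([C@H](O[Si](CC)(CC)CC)[C@H](OC(C)=O)C(=C)C(=O)OC)[C@@H]1COCc3ccc(OC)cc3 | intermediate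
23 | methyl 9-acetoxy-4,5-epoxy-13-(PMB-oxy)-8-(TES-oxy)-11,13-dihydrogermacr-1(10)-en-12,6-olid-14-oate (C4–C9 as in 33, C13 trans to C8, ring-cis C1=C10) | CC[Si](CC)(CC)O[C@H]1[C@H]2[C@H](COCc3ccc(OC)cc3)C(=O)O[C@@H]2[C@@H]2O[C@]2(C)CC/C=C(/C(=O)OC)[C@H]1OC(C)=O | intermediate
24 | methyl 9-acetoxy-4,5-epoxy-13-hydroxy-8-(TES-oxy)-11,13-dihydrogermacr-1(10)-en-12,6-olid-14-oate | CC[Si](CC)(CC)O[C@H]1[C@H]2[C@H](CO)C(=O)O[C@@H]2[C@@H]2O[C@]2(C)CC/C=C(/C(=O)OC)[C@H]1OC(C)=O | intermediate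
25 | 13-O-methanesulfonate of 24 | CC[Si](CC)(CC)O[C@H]1[C@H]2[C@H](COS(C)(=O)=O)C(=O)O[C@@H]2[C@@H]2O[C@]2(C)CC/C=C(/C(=O)OC)[C@H]1OC(C)=O | intermediate
26 | methyl 9-acetoxy-4,5-epoxy-8-(TES-oxy)germacra-1(10),11(13)-dien-12,6-olid-14-oate | CC[Si](CC)(CC)O[C@H]1[C@H]2C(=C)C(=O)O[C@@H]2[C@@H]2O[C@]2(C)CC/C=C(/C(=O)OC)[C@H]1OC(C)=O | intermediate
27 | methyl 9-acetoxy-4,5-epoxy-8-hydroxygermacra-1(10),11(13)-dien-12,6-olid-14-oate | O[C@H]1[C@H]2C(=C)C(=O)O[C@@H]2[C@@H]2O[C@]2(C)CC/C=C(/C(=O)OC)[C@H]1OC(C)=O | intermediate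
28 | methyl 2-(hydroxymethyl)prop-2-enoate | C=C(CO)C(=O)OC | starting material
29 | methyl 2-[(TBS-oxy)methyl]prop-2-enoate | C=C(CO[Si](C)(C)C(C)(C)C)C(=O)OC | intermediate
30 | 2-[(TBS-oxy)methyl]prop-2-enoic acid | C=C(CO[Si](C)(C)C(C)(C)C)C(=O)O | intermediate
31 | 2-[(TBS-oxy)methyl]prop-2-enoic 2,4,6-trichlorobenzoic anhydride | C=C(CO[Si](C)(C)C(C)(C)C)C(=O)OC(=O)c1c(Cl)cc(Cl)cc1Cl | intermediate
32 | methyl 9-acetoxy-4,5-epoxy-8-{2-[(TBS-oxy)methyl]prop-2-enoyloxy}germacra-1(10),11(13)-dien-12,6-olid-14-oate | C=C(CO[Si](C)(C)C(C)(C)C)C(=O)O[C@H]1[C@H]2C(=C)C(=O)O[C@@H]2[C@@H]2O[C@]2(C)CC/C=C(/C(=O)OC)[C@H]1OC(C)=O | intermediate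
33 | CNP0147016.1: methyl (4R,5S,6S,7R,8S,9R)-9-acetoxy-4,5-epoxy-8-[2-(hydroxymethyl)prop-2-enoyloxy]germacra-1(10),11(13)-dien-12,6-olid-14-oate, ring-cis C1=C10 | C=C(CO)C(=O)O[C@H]1[C@H]2C(=C)C(=O)O[C@@H]2[C@@H]2O[C@]2(C)CC/C=C(/C(=O)OC)[C@H]1OC(C)=O | target

**Count**
Total steps: 25. Longest linear sequence: 23 (steps 1–21, 24, 25); steps 22–23 make the side-chain acid.

**Three steps most likely to fail, with fallbacks**

Step 18 (ring-closing metathesis onto a hindered acrylate to a ten-membered trisubstituted enoate) is the weakest point; it may stall or give dimers. The fallback closes the ring at C9–C10 instead and sets out from bis-silyl ether 19. Lemieux–Johnson cleavage of its only alkene (OsO4 cat., NaIO4, 2,6-lutidine, dioxane/water) gives the C1 aldehyde F1. Wittig olefination with Ph3P=C(I)CO2Me (from Ph3P=CHCO2Me and N-iodosuccinimide) gives the (Z)-2-iodo enoate F2, with C2 cis to iodine. Swern oxidation as in step 15 gives the iodo enoate aldehyde F3. An intramolecular Nozaki–Hiyama–Kishi coupling (CrCl2 in excess, NiCl2 cat., degassed DMSO/THF, 2 mM; zerovalent nickel inserts into C–I and the vinyl group passes to trivalent chromium) adds C10 to the C9 aldehyde with retention of alkene geometry and Felkin–Anh selectivity, giving the macrocyclic C9 alcohol F4. Acetylation (Ac2O, pyridine) brings the material back to the route at 23.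

Step 13 (ketoreductase on a bulky lactone ketone) may find no enzyme with useful rate or selectivity. The fallback is a chemical, catalyst-controlled reduction and sets out from ketol 17. Selective silylation of the primary hydroxyl (TESCl 1.05 equiv, imidazole, −20 °C) gives the silyloxy ketone F5. Corey–Bakshi–Shibata reduction ((S)-2-methyl-CBS-oxazaborolidine, catecholborane, toluene, −78 °C; the lactone carbon acts as the large group and catecholborane spares the terminal alkene) gives the (S)-carbinol F6. A second silylation (TESCl, imidazole) returns to the route at 19.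

Step 16 (vinylalumination) may suffer from the Lewis-acidic aluminium reagent attacking the epoxide or lactone, or from poor conversion of the hindered aldehyde. The fallback uses a masked acrylate and sets out from aldehyde 20. Aldol addition of the lithium enolate of methyl 3-(dimethylamino)propanoate (LiN(iPr)2, THF, −78 °C; again Felkin–Anh at C9) gives the amino ester aldol F7 as C10 epimers. N-Methylation (MeI, MeOH) followed by NaHCO3 eliminates trimethylamine and unveils the acrylate, returning to the route at 21; the C9 epimer, if formed, is removed by chromatography there.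

Further compounds
F1 | step 18 | (3R,4S,5S)-4-[(1S)-1,2-bis(TES-oxy)ethyl]-5-[(2S,3R)-3-methyl-3-(3-oxopropyl)oxiran-2-yl]-3-(PMB-oxymethyl)oxolan-2-one | O=C1O[C@H]([C@@H]2O[C@]2(C)CCC=O)[C@@H]([C@H](O[Si](CC)(CC)CC)CO[Si](CC)(CC)CC)[C@@H]1COCc3ccc(OC)cc3
F2 | step 18 | (Z)-2-iodo enoate: F1 with CHO converted into CH=C(I)CO2Me, C2 cis to I | O=C1O[C@H]([C@@H]2O[C@]2(C)CC/C=C(/C(=O)OC)I)[C@@H]([C@H](O[Si](CC)(CC)CC)CO[Si](CC)(CC)CC)[C@@H]1COCc3ccc(OC)cc3
F3 | step 18 | iodo enoate aldehyde: F2 with the primary CH2OTES converted into the C9 aldehyde | O=C1O[C@H]([C@@H]2O[C@]2(C)CC/C=C(/C(=O)OC)I)[C@@H]([C@H](O[Si](CC)(CC)CC)C=O)[C@@H]1COCc3ccc(OC)cc3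
F4 | step 18 | methyl 4,5-epoxy-9-hydroxy-13-(PMB-oxy)-8-(TES-oxy)-11,13-dihydrogermacr-1(10)-en-12,6-olid-14-oate (C4–C9 as in 33) | CC[Si](CC)(CC)O[C@H]1[C@H]2[C@H](COCc3ccc(OC)cc3)C(=O)O[C@@H]2[C@@H]2O[C@]2(C)CC/C=C(/C(=O)OC)[C@H]1O
F5 | step 13 | (3R,4S,5S)-3-(PMB-oxymethyl)-5-Ox-4-[(TES-oxy)acetyl]oxolan-2-one | O=C1O[C@H]([C@@H]2O[C@]2(C)CCC=C)[C@@H](C(=O)CO[Si](CC)(CC)CC)[C@@H]1COCc3ccc(OC)cc3
F6 | step 13 | (3R,4R,5S)-4-[(1S)-1-hydroxy-2-(TES-oxy)ethyl]-3-(PMB-oxymethyl)-5-Ox-oxolan-2-one | O=C1O[C@H]([C@@H]2O[C@]2(C)CCC=C)[C@@H]([C@H](O)CO[Si](CC)(CC)CC)[C@@H]1COCc3ccc(OC)cc3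
F7 | step 16 | (3R,4S,5S)-4-[(1S,2R)-3-(dimethylaminomethyl)-2-hydroxy-4-methoxy-4-oxo-1-(TES-oxy)butyl]-3-(PMB-oxymethyl)-5-Ox-oxolan-2-one, C10 epimers | O=C1O[C@H]([C@@H]2O[C@]2(C)CCC=C)[C@@H]([C@H](O[Si](CC)(CC)CC)[C@H](O)C(CN(C)C)C(=O)OC)[C@@H]1COCc3ccc(OC)cc3
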